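## Structural features

- The target is a flavone. Benzo ring A is fused through C4a–C8a to the 4-pyranone ring C, and C2 of ring C carries, through the C2–C1' bond, a 2'-hydroxy-6'-methoxyphenyl ring B.
- Ring A has no free position: C5 OMe, C6 OH, C7 OMe and C8 OMe lie between the fusion atoms C4a (bonded to the C4 carbonyl) and C8a (bonded to O1).
- There is no stereocentre. The C2–C1' axis is flanked on the chromone side only by H-3 and O1, so it should rotate freely and stereochemistry is not an issue.
- The fragile elements are three. The C6 hydroxyl is para to the oxygen on C8a, so ring A is a hydroquinone monoether that air or base can oxidise to a quinone. A free 2'-hydroxyl next to an open three-carbon bridge can close the wrong ring. The acetal and MOM groups used on the way are acid-labile.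
- The real difficulty is the regiochemistry of ring A: one free hydroxyl at C6 between methoxy groups at C5 and C7. Electrophilic substitution is impossible on a full ring, and selective methylation of a polyphenol would be unreliable.
- The key step uses the contiguous array C8a(O)–C8(OMe)–C7(OMe)–C6(O). These are the four carbons of a squaric diester: the two ester carbons become C7 and C8, and the two carbonyl carbons become C6 and C8a, whose oxygens are exactly the two that are not methylated. Only C5 (with its methoxy group) and C4a (with C4 attached) have to come from an alkenyl unit.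

## Logic of the disconnections

**17 ⇒ 16 ⇒ 15.** Ring C is opened at O1–C2, and the three O–CH2 bonds of the MOM ethers are cut in the same operation. An o-hydroxyaryl ynone already holds C2, C3 and C4 at the oxidation level of the pyranone and closes by conjugate addition. The target becomes an open diaryl ynone, and one acid treatment both frees the phenols and closes the ring. The forward step must close 6-endo through the C8a hydroxyl and not 5-exo. The C6 and C2' hydroxyls must have no productive closure of their own, and air must be kept from the free hydroquinone-type ring.

**15 ⇒ 14 ⇒ 9 + 13 (from 12).** The C4–C3 bond is cut, with one adjustment of oxidation level. The cut gives two aromatic halves of similar size. C4 stays on ring A, so the direction of the later ring closure is fixed by constitution. The forward steps need an acetylide that adds to the di-ortho-substituted aldehyde 9, and an oxidant neutral enough to leave three MOM ethers and an ynone untouched.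

**12 ⇒ 11 ⇒ 10.** The C2–C3 bond is cut: the formyl carbon of 10 is the future C2 and the added carbon is C3. The phenol is masked first, because a free ortho hydroxyl deactivates the aldehyde towards homologation and would later quench the acetylide. The mask must survive base and organolithium and fall under the same acid as the ring A masks.

**9 ⇒ 8 ⇒ 7.** No skeletal bond is cut; the two MOM O–CH2 bonds and the acetal C–O bonds are adjusted. The dimethyl acetal is hydrolysed before the MOM groups go on. This avoids having to tell one acetal from another, and the formyl group makes the hydroquinone less prone to oxidation. The forward alkylation must also reach the hydroxyl that is hydrogen-bonded to the aldehyde.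

**7 ⇒ 6 ⇒ 5 ⇒ 4.** This is the strategic cut. The C4a–C8a bond is broken and C6 is reconnected to C8a as a four-membered ring.
- The hexasubstituted benzene reduces to a cyclobutenone in which C6, C7, C8 and C8a already carry their oxygens at the right alkylation state.
- Atom by atom, 4 and 7 map onto ring A without conflict. The (1E) geometry of 4 is what retentive metalation of 1 delivers, so the structures stand as drawn.
- The carbinol of 4 is left free on purpose. A free hydroxyl is the strongest outward-rotating donor, and both ring A phenols later receive the same mask, so an O-protected carbinol would add steps and no selectivity.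
- The acetal keeps C4 at the aldehyde level without placing an acceptor on the nucleophilic alkene.
- The forward step needs outward rotation of the carbinol oxygen and conditions free of oxygen and acid.

**4 ⇒ 3 + 2; 3 ⇒ 1.** The C5–C6 bond is cut. Because 2 is symmetric, either carbonyl gives the same adduct. The forward step needs metalation of 1 at C1 only and a single 1,2-addition.

## Other disconnections considered

**Alternative 1: isoxazole as masked diketone.**
- Cut: C4–C3, with C2 held at the ketone level by a temporary oxygen.
- Forward key step: the ring A nitrile oxide A2 (2,4,5-trimethoxy-3,6-bis(methoxymethoxy)benzonitrile oxide) would undergo 1,3-dipolar cycloaddition with the alkyne A3 (1-(benzyloxy)-2-ethynyl-3-methoxybenzene). The product would be the 3,5-diaryl isoxazole A1 (5-[2-(benzyloxy)-6-methoxyphenyl]-3-[2,4,5-trimethoxy-3,6-bis(methoxymethoxy)phenyl]-1,2-oxazole). Reductive N–O cleavage (Mo(CO)6, wet MeCN) and acid would then unmask the three-carbon unit and close ring C, and hydrogenolysis would free the 2'-hydroxyl.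
- In its favour: A2 would come from 9 by oximation and oxidation. A di-ortho-substituted nitrile oxide should be slow to dimerise. The 3,5-regiochemistry with a terminal alkyne is dependable. The isoxazole is a robust, storable intermediate.
- Against it here: after N–O cleavage the bridge is a diketone equivalent with both ends at the carbonyl level, so either ring could supply the pyranone oxygen. The 2'-oxygen must therefore stay blocked by a group that survives the acid, and this costs a separate hydrogenolysis. Dipole and dipolarophile are both doubly ortho-substituted, so the cycloaddition should be slow.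
- Comparison: structurally this plan does not address ring A at all and would still need 9 from the chosen route. Mechanistically it is the equal of the chosen plan in regiocontrol at C3, and it is better in needing no organolithium and no alcohol oxidation at the coupling stage. In step economy it is worse: about five operations from 9 against three.

**Alternative 2: aryne and chromone carboxylate.**
- Cut: C2–C1', with a temporary lactone bridge from C2'–O to the carboxyl carbon on C3.
- Forward key step: CsF would release the aryne from A6 (3-methoxy-2-(trimethylsilyl)phenyl trifluoromethanesulfonate). The carboxylate of A5 (6-(benzyloxy)-5,7,8-trimethoxy-4-oxo-4H-chromene-3-carboxylic acid) would add through oxygen at the aryne carbon remote from the methoxy group. The resulting aryl anion would add to C2, and the pyranone would open. The product would be the 3-aroylcoumarin A4 (3-[5-(benzyloxy)-2-hydroxy-3,4,6-trimethoxybenzoyl]-5-methoxy-2H-chromen-2-one).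
- In its favour: the polarisation of the methoxy aryne places oxygen at C2' and carbon at C1' as the target requires. The 2'-oxygen arrives without a protecting group, which is a point where this plan is better. The conditions are mild and fluoride-triggered.
- Against it here:
  - A4 is a coumarin, not a flavone. The lactone must be opened, the carboxyl carbon lost, and ring C re-closed through the C8a oxygen.
  - C2 was arylated at the aldehyde level, so re-closure arrives at the dihydro (flavanone) oxidation level and a dehydrogenation is needed, then debenzylation.
  - The aryl anion could instead attack its own ester carbonyl, the usual aryne insertion into an acid C–O bond.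
  - A5 needs a fully substituted ring A with a differentiated C6 oxygen, so the central problem is untouched.
- Comparison: on structure it solves the smaller problem (ring B attachment) and leaves the larger one. On mechanism it is less secure at the anion-partitioning stage. On step economy it is clearly longer.

**Alternative 3: symmetric ring A aryne and an arylpropiolic acid.**
- Cut: C4a–C4 and C8a–O1 on ring A, and O1–C2.
- Forward key step: CsF would release a symmetric aryne from A8 (4,7-dimethoxy-2,2-dimethyl-6-(trimethylsilyl)-1,3-benzodioxol-5-yl trifluoromethanesulfonate). The carboxylate of A9 (3-[2-(benzyloxy)-6-methoxyphenyl]prop-2-ynoic acid) would add through oxygen and the aryl anion would attack the carboxyl carbon. The o-acylphenoxide would then add to the ynone. The product would be A7, the 6,7-O-isopropylidene derivative of 2-[2-(benzyloxy)-6-methoxyphenyl]-6,7-dihydroxy-5,8-dimethoxy-4H-chromen-4-one.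
- In its favour: one operation would form two ring A bonds and ring C at the flavone oxidation level. The symmetry of the aryne removes any regiochemical question in the insertion. The conditions are milder than a thermolysis at 110 °C. In convergence and in the construction of ring C this plan is better than the chosen one.
- Against it here: ring A arrives as a symmetric 6,7-catechol. After acetonide removal the 7-hydroxyl must be methylated in the presence of the 6-hydroxyl. The 7-hydroxyl is the more acidic through conjugation with C4=O, so this is plausible, but it rests on a selectivity between two neighbouring phenols. A8 is a hexasubstituted arene whose preparation would be a multistep sequence of its own, and the aryne is flanked by two methoxy groups.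
- Comparison: structurally the chosen plan writes the 6-OH/7-OMe distinction into the starting diester, whereas this plan defers it to the end. Mechanistically both key steps are of known types. In step economy the endgame from A7 (acetonide removal, selective methylation, hydrogenolysis) is about as long as the chosen one, but making A8 and A9 makes the whole longer.

Key step: step 2

Remark on the chemistry: the carbinol carbons of 4 and 14 are formed racemic and are destroyed in steps 2 and 8, so no stereocontrol is planned; in step 9 the order in which the MOM groups fall and ring C closes is immaterial and is drawn through the fully deprotected ynone 16.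

## Route

Step 1
Reactants: 1 (E)-1,3,3-trimethoxyprop-1-ene; 2 dimethyl squarate
Product: 4 4-hydroxy-2,3-dimethoxy-4-[(1E)-1,3,3-trimethoxyprop-1-en-1-yl]cyclobut-2-en-1-one (racemic), via vinyllithium 3 (not isolated)
Conditions: 1, t-BuLi, THF, −78 → −40 °C; then 2, THF, −78 °C; aq. NH4Cl, −78 °C
Reagents that add atoms: none
Why: Directed α-lithiation of an enol ether, in which the acetal oxygens lie cis to the C1–H and guide t-BuLi to it; the configurationally stable vinyllithium keeps the E geometry and adds once, 1,2, to one carbonyl of the squarate at −78 °C, giving a racemic carbinol that step 2 erases.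

Step 2
Reactants: 4 4-hydroxy-2,3-dimethoxy-4-[(1E)-1,3,3-trimethoxyprop-1-en-1-yl]cyclobut-2-en-1-one
Product: 7 2-(dimethoxymethyl)-3,5,6-trimethoxybenzene-1,4-diol, via dienylketene 5 (not isolated), via cyclohexadienone 6 (not isolated)
Conditions: toluene (degassed, 0.02 M), 110 °C, Ar
Reagents that add atoms: none
Why: Heat opens the C1–C4 bond of the cyclobutenone in a conrotatory four-electron process to the dienylketene 5; the carbinol oxygen, the strongest donor on the breaking bond, rotates outward, so the alkenyl arm turns inward and ends cis to the ketene (3Z), the only geometry that can close. A disrotatory six-electron electrocyclisation then joins the ketene carbon (future C8a) to the enol-ether β-carbon (future C4a), a polarity-matched pair, and closes ring A as the six-membered cyclohexa-2,4-dienone 6. Enolisation of 6 moves the C4a hydrogen to the C8a oxygen, aromatises the ring to 7 and removes the only sp3 centre formed, so no stereocentre has to be controlled. The closest known reaction type is the Moore rearrangement of 4-alkenyl-4-hydroxycyclobutenones to hydroquinones. The only selectivity needed is torquoselectivity, since 2 is symmetric and was attacked once, and every ring A oxygen already sits on the open chain. The dimethoxymethyl group lies on the inward side of the closing terminus, which should be tolerable because the partner terminus is a linear ketene carbon with no inward substituent. High dilution, exclusion of oxygen and base-washed glassware are meant to keep the ketene from bimolecular capture, the hydroquinone from oxidation and the acetal from ionisation.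

Step 3
Reactants: 7 2-(dimethoxymethyl)-3,5,6-trimethoxybenzene-1,4-diol
Product: 8 2,5-dihydroxy-3,4,6-trimethoxybenzaldehyde
Conditions: 1 M HCl, THF, 0 °C → rt, Ar
Reagents that add atoms: water, O
Why: Acid hydrolysis of an aryl dimethyl acetal; the electron-rich ring stabilises the oxocarbenium ion, so dilute acid suffices, and the formyl group then makes the hydroquinone less prone to air oxidation.

Step 4
Reactants: 8 2,5-dihydroxy-3,4,6-trimethoxybenzaldehyde
Product: 9 2,4,5-trimethoxy-3,6-bis(methoxymethoxy)benzaldehyde
Conditions: NaH, MOMCl, DMF, 0 °C → rt, Ar
Reagents that add atoms: chloromethyl methyl ether (MOMCl), COCCl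
Why: Williamson-type O-alkylation of the bis-phenoxide; NaH breaks the hydrogen bond of the chelated ortho hydroxyl that amine bases tend to leave untouched, the aldehyde cannot enolise, and no ring position is free for C-alkylation.

Step 5
Reactants: 10 2-hydroxy-6-methoxybenzaldehyde
Product: 11 2-methoxy-6-(methoxymethoxy)benzaldehyde
Conditions: NaH, MOMCl, DMF, 0 °C → rt
Reagents that add atoms: chloromethyl methyl ether (MOMCl), COCCl
Why: Williamson-type O-alkylation of a chelated phenoxide; the MOM ether tolerates the base and organolithium of steps 6 and 7 and falls under the acid of step 9.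

Step 6
Reactants: 11 2-methoxy-6-(methoxymethoxy)benzaldehyde
Product: 12 2-ethynyl-1-methoxy-3-(methoxymethoxy)benzene
Conditions: dimethyl (1-diazo-2-oxopropyl)phosphonate, K2CO3, MeOH, rt
Reagents that add atoms: dimethyl (1-diazo-2-oxopropyl)phosphonate, COP(=O)(OC)C(=[N+]=[N-])C(C)=O
Why: Seyferth–Gilbert homologation in the Ohira–Bestmann variant; methanolysis of the reagent releases the diazomethylphosphonate, which turns the non-enolisable aldehyde into the terminal alkyne under mild base that leaves the MOM ether alone.

Step 7
Reactants: 12 2-ethynyl-1-methoxy-3-(methoxymethoxy)benzene; 9 2,4,5-trimethoxy-3,6-bis(methoxymethoxy)benzaldehyde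
Product: 14 3-[2-methoxy-6-(methoxymethoxy)phenyl]-1-[2,4,5-trimethoxy-3,6-bis(methoxymethoxy)phenyl]prop-2-yn-1-ol (racemic), via lithium acetylide 13 (not isolated)
Conditions: 12, n-BuLi, THF, −78 °C; then 9, −78 → 0 °C; aq. NH4Cl
Reagents that add atoms: none
Why: Acetylide addition to a non-enolisable aldehyde; the alkyne C–H is removed far faster than any ring position next to the MOM ether, and the slim nucleophile tolerates the two ortho substituents of 9; the racemic carbinol is oxidised in step 8.

Step 8
Reactants: 14 3-[2-methoxy-6-(methoxymethoxy)phenyl]-1-[2,4,5-trimethoxy-3,6-bis(methoxymethoxy)phenyl]prop-2-yn-1-ol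
Product: 15 3-[2-methoxy-6-(methoxymethoxy)phenyl]-1-[2,4,5-trimethoxy-3,6-bis(methoxymethoxy)phenyl]prop-2-yn-1-one
Conditions: MnO2, CH2Cl2, rt
Reagents that add atoms: none
Why: MnO2 oxidation of a doubly activated (benzylic and propargylic) alcohol; the neutral heterogeneous oxidant leaves the three MOM ethers and the ynone intact.

Step 9
Reactants: 15 3-[2-methoxy-6-(methoxymethoxy)phenyl]-1-[2,4,5-trimethoxy-3,6-bis(methoxymethoxy)phenyl]prop-2-yn-1-one
Product: 17 6,2'-dihydroxy-5,7,8,6'-tetramethoxyflavone, via triphenol ynone 16 (not isolated)
Conditions: HCl (1.25 M in MeOH), degassed, 50 °C, Ar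
Reagents that add atoms: none
Why: Acidic methanol transfers the three MOM groups to the solvent, and the freed C8a hydroxyl adds to the protonated ynone at C2 in a 6-endo-dig oxa-Michael addition; it is the only phenol that can reach this carbon, since the C6 hydroxyl is meta to the acyl group and the C2' hydroxyl could only attack the electron-poor α-carbon.

## Compound list

1 | (E)-1,3,3-trimethoxyprop-1-ene | CO/C=C/C(OC)OC | starting material
2 | dimethyl squarate (3,4-dimethoxycyclobut-3-ene-1,2-dione) | COC1=C(OC)C(=O)C1=O | starting material
3 | [(1E)-1,3,3-trimethoxyprop-1-en-1-yl]lithium | CO/C([Li])=C/C(OC)OC | intermediate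
4 | 4-hydroxy-2,3-dimethoxy-4-[(1E)-1,3,3-trimethoxyprop-1-en-1-yl]cyclobut-2-en-1-one (racemic) | CO/C(=C/C(OC)OC)C1(O)C(OC)=C(OC)C1=O | intermediate
5 | (3Z,5E)-4-hydroxy-2,3,5,7,7-pentamethoxyhepta-1,3,5-trien-1-one | O=C=C(OC)/C(OC)=C(O)\C(OC)=C/C(OC)OC | intermediate
6 | 6-(dimethoxymethyl)-4-hydroxy-2,3,5-trimethoxycyclohexa-2,4-dien-1-one (racemic) | COC(OC)C1C(=O)C(OC)=C(OC)C(O)=C1OC | intermediate
7 | 2-(dimethoxymethyl)-3,5,6-trimethoxybenzene-1,4-diol | COC(OC)c1c(O)c(OC)c(OC)c(O)c1OC | intermediate
8 | 2,5-dihydroxy-3,4,6-trimethoxybenzaldehyde | O=Cc1c(O)c(OC)c(OC)c(O)c1OC | intermediate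
9 | 2,4,5-trimethoxy-3,6-bis(methoxymethoxy)benzaldehyde | O=Cc1c(OCOC)c(OC)c(OC)c(OCOC)c1OC | intermediate
10 | 2-hydroxy-6-methoxybenzaldehyde | COc1cccc(O)c1C=O | starting material
11 | 2-methoxy-6-(methoxymethoxy)benzaldehyde | COCOc1cccc(OC)c1C=O | intermediate
12 | 2-ethynyl-1-methoxy-3-(methoxymethoxy)benzene | C#Cc1c(OC)cccc1OCOC | intermediate
13 | {[2-methoxy-6-(methoxymethoxy)phenyl]ethynyl}lithium | [Li]C#Cc1c(OC)cccc1OCOC | intermediate
14 | 3-[2-methoxy-6-(methoxymethoxy)phenyl]-1-[2,4,5-trimethoxy-3,6-bis(methoxymethoxy)phenyl]prop-2-yn-1-ol (racemic) | COCOc1cccc(OC)c1C#CC(O)c1c(OCOC)c(OC)c(OC)c(OCOC)c1OC | intermediate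
15 | 3-[2-methoxy-6-(methoxymethoxy)phenyl]-1-[2,4,5-trimethoxy-3,6-bis(methoxymethoxy)phenyl]prop-2-yn-1-one | COCOc1cccc(OC)c1C#CC(=O)c1c(OCOC)c(OC)c(OC)c(OCOC)c1OC | intermediate
16 | 1-(2,5-dihydroxy-3,4,6-trimethoxyphenyl)-3-(2-hydroxy-6-methoxyphenyl)prop-2-yn-1-one | COc1cccc(O)c1C#CC(=O)c1c(O)c(OC)c(OC)c(O)c1OC | intermediate
17 | 6,2'-dihydroxy-5,7,8,6'-tetramethoxyflavone | COc1cccc(O)c1-c1cc(=O)c2c(OC)c(O)c(OC)c(OC)c2o1 | target

## Step count and least certain steps

Total: 9 steps. Longest linear sequence: 7 steps (steps 1, 2, 3, 4, 7, 8, 9); steps 5 and 6 form the ring B branch.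

**Step 2 (key step).** Three processes are the most likely to spoil it.
- Air could oxidise the very electron-rich hydroquinone to the quinone during the hot reaction or the isolation.
- The ortho-hydroxy acetal could ionise with loss of methanol.
- The ketene could be captured bimolecularly if closure onto the substituted terminus is slow.

The fallback isolates ring A at the quinone level and changes the order of the later operations. It sets out from 4. Thermolysis as before, followed by deliberate oxidation with Ag2O, should give the non-phenolic and purifiable 2-(dimethoxymethyl)-3,5,6-trimethoxycyclohexa-2,5-diene-1,4-dione F1. Reduction with Na2S2O4 returns 7, which is not stored but alkylated at once (NaH, MOMCl) to 1-(dimethoxymethyl)-2,4,5-trimethoxy-3,6-bis(methoxymethoxy)benzene F2. Hydrolysis of the aryl dimethyl acetal under conditions too mild for aryl MOM ethers (PPTS, wet acetone) comes back to the route at 9. If the closure itself were at fault, the detour given under step 1 avoids the substituted terminus altogether.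

**Step 1.** The metalation could go astray: removal of the acetal hydrogen at C3, or addition of t-BuLi to the enol ether, in place of the wanted C1 lithiation. A second addition to the squarate is a lesser risk. The fallback uses the long-established α-lithiated methyl vinyl ether and brings in C4 afterwards. It sets out from 2.
- (1-Methoxyethenyl)lithium F3, made from methyl vinyl ether and t-BuLi, adds to 2 to give 4-hydroxy-2,3-dimethoxy-4-(1-methoxyethenyl)cyclobut-2-en-1-one F4.
- The same thermal rearrangement gives 2,3,5-trimethoxybenzene-1,4-diol F5.
- NaH and MOMCl give 1,3,4-trimethoxy-2,5-bis(methoxymethoxy)benzene F6.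
- The only ring hydrogen of F6 lies between a MOM ether and a methoxy group, so directed ortho-lithiation (n-BuLi, TMEDA, THF) should give [2,4,5-trimethoxy-3,6-bis(methoxymethoxy)phenyl]lithium F7.
- Formylation of F7 with DMF comes back to the route at 9, in the same number of operations as the main line.

**Step 9.** Ring closure could take the 5-exo course to the aurone skeleton, or the free hydroquinone-type ynone could be oxidised before it cyclises. The fallback fixes the site of attack by turning the alkyne into a vinylogous amide first. It sets out from 15. Conjugate addition of Et2NH in EtOH should give (2E)-3-(diethylamino)-3-[2-methoxy-6-(methoxymethoxy)phenyl]-1-[2,4,5-trimethoxy-3,6-bis(methoxymethoxy)phenyl]prop-2-en-1-one F8. Methanolic HCl then removes the MOM groups, and the C8a hydroxyl displaces the amine by addition–elimination at C2, where no five-membered closure is possible. The sequence comes back at 17.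

**Step 6.** The homologation could stall, because the aldehyde is electron-rich and flanked by two ortho oxygen substituents, so attack of the phosphonate anion is slow. The fallback is the Corey–Fuchs sequence. It sets out from 11. CBr4 and PPh3 should give 2-(2,2-dibromoethenyl)-1-methoxy-3-(methoxymethoxy)benzene F9. Two equivalents of n-BuLi convert F9 by bromine–lithium exchange, rearrangement and deprotonation directly into the acetylide 13, which is used in step 7 without isolating 12.

## Further compounds

F1 | step 2 | 2-(dimethoxymethyl)-3,5,6-trimethoxycyclohexa-2,5-diene-1,4-dione | COC(OC)C1=C(OC)C(=O)C(OC)=C(OC)C1=O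
F2 | step 2 | 1-(dimethoxymethyl)-2,4,5-trimethoxy-3,6-bis(methoxymethoxy)benzene | COC(OC)c1c(OCOC)c(OC)c(OC)c(OCOC)c1OC
F3 | step 1 | (1-methoxyethenyl)lithium | [Li]C(=C)OC
F4 | step 1 | 4-hydroxy-2,3-dimethoxy-4-(1-methoxyethenyl)cyclobut-2-en-1-one (racemic) | C=C(OC)C1(O)C(OC)=C(OC)C1=O
F5 | step 1 | 2,3,5-trimethoxybenzene-1,4-diol | COc1cc(O)c(OC)c(OC)c1O
F6 | step 1 | 1,3,4-trimethoxy-2,5-bis(methoxymethoxy)benzene | COCOc1cc(OC)c(OCOC)c(OC)c1OC
F7 | step 1 | [2,4,5-trimethoxy-3,6-bis(methoxymethoxy)phenyl]lithium | [Li]c1c(OCOC)c(OC)c(OC)c(OCOC)c1OC
F8 | step 9 | (2E)-3-(diethylamino)-3-[2-methoxy-6-(methoxymethoxy)phenyl]-1-[2,4,5-trimethoxy-3,6-bis(methoxymethoxy)phenyl]prop-2-en-1-one | CCN(CC)/C(=C/C(=O)c1c(OCOC)c(OC)c(OC)c(OCOC)c1OC)c1c(OC)cccc1OCOC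
F9 | step 6 | 2-(2,2-dibromoethenyl)-1-methoxy-3-(methoxymethoxy)benzene | COCOc1cccc(OC)c1C=C(Br)Br
A1 | alternative 1 | 5-[2-(benzyloxy)-6-methoxyphenyl]-3-[2,4,5-trimethoxy-3,6-bis(methoxymethoxy)phenyl]-1,2-oxazole | COCOc1c(OC)c(OC)c(OCOC)c(OC)c1-c1cc(-c2c(OC)cccc2OCc2ccccc2)on1
A2 | alternative 1 | 2,4,5-trimethoxy-3,6-bis(methoxymethoxy)benzonitrile oxide | COCOc1c(OC)c(OC)c(OCOC)c(OC)c1C#[N+][O-]
A3 | alternative 1 | 1-(benzyloxy)-2-ethynyl-3-methoxybenzene | C#Cc1c(OC)cccc1OCc1ccccc1
A4 | alternative 2 | 3-[5-(benzyloxy)-2-hydroxy-3,4,6-trimethoxybenzoyl]-5-methoxy-2H-chromen-2-one | O=c1oc2cccc(OC)c2cc1C(=O)c1c(O)c(OC)c(OC)c(OCc2ccccc2)c1OC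
A5 | alternative 2 | 6-(benzyloxy)-5,7,8-trimethoxy-4-oxo-4H-chromene-3-carboxylic acid | O=C(O)c1coc2c(OC)c(OC)c(OCc3ccccc3)c(OC)c2c1=O
A6 | alternative 2 | 3-methoxy-2-(trimethylsilyl)phenyl trifluoromethanesulfonate | COc1cccc(OS(=O)(=O)C(F)(F)F)c1[Si](C)(C)C
A7 | alternative 3 | 6-[2-(benzyloxy)-6-methoxyphenyl]-4,9-dimethoxy-2,2-dimethyl-8H-[1,3]dioxolo[4,5-g]chromen-8-one | COc1cccc(OCc2ccccc2)c1-c1cc(=O)c2c(OC)c3OC(C)(C)Oc3c(OC)c2o1
A8 | alternative 3 | 4,7-dimethoxy-2,2-dimethyl-6-(trimethylsilyl)-1,3-benzodioxol-5-yl trifluoromethanesulfonate | COc1c2OC(C)(C)Oc2c(OC)c([Si](C)(C)C)c1OS(=O)(=O)C(F)(F)F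
A9 | alternative 3 | 3-[2-(benzyloxy)-6-methoxyphenyl]prop-2-ynoic acid | COc1cccc(OCc2ccccc2)c1C#CC(=O)O
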